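**Retrosynthetic overview**

1. The target is the C2-symmetric (3R,6R,3'R,6'R)-ε,ε-carotene-3,3'-diol. Cutting C11=C12 and C11'=C12' (double Wittig) gives the commercial C10 trienedial 15 and two equivalents of one C15 phosphonium salt 14; 14 comes from the ring aldehyde 9 (C6–C7HO) by a C7=C8 Horner–Wadsworth–Emmons reaction with the C5 phosphonate 10.
2. Enabling feature: in each six-membered ring (C1–C6) the C3 carbinol is allylic to C4=C5(C18). At the ketone level the ring is a 3-methylcyclohex-2-enone whose C4=C5 bond is an aldol-condensation retron. The quaternary C1 lies β to C3=O (Michael retron), and C6, between C5=O and C7 at the ester level, is an acetoacetate carbon.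
3. Key step: Lewis-acid Michael/aldol-condensation annulation of ethyl acetoacetate 1 with mesityl oxide 2. The fragments are joined at the hindered C1–C6 bond and the ring is then closed by forming C4=C5, which puts all ten end-group carbons and both oxygen functions (C3, C7) in place.
4. Stereocentres: C3 is set by Corey–Bakshi–Shibata reduction (reagent control). C6 is labile in keto ester 5 and is fixed at the same step, when the two C6-epimeric alcohols are separated. The symmetric dimerisation removes residual enantiomer as a meso-type diastereomer.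
5. Ring order: the ε-ring is made once (step 1), before any stereocentre or chain carbon; the two rings of the target are two copies of it, joined through the C10 unit in step 9.

Key step: step 1

Assumption: carotenoid numbering is used for atoms; commercial 10 (an E/Z mixture, drawn as E) reacts through one delocalised anion, and 15 is the commercial all-E dialdehyde.

**Route**

Step 1
Reactants: 1 ethyl acetoacetate; 2 mesityl oxide (4-methylpent-3-en-2-one)
Product: 5 (±)-ethyl 2,6,6-trimethyl-4-oxocyclohex-2-ene-1-carboxylate, via Michael adduct 3 (not isolated), via aldol 4 (not isolated)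
Conditions: ZnCl2 (0.2 equiv), toluene, reflux, Dean–Stark (−H2O)
Reagents that add atoms: none
Why: ZnCl2 chelates the β-keto ester as its zinc enolate and activates the enone, so the acetoacetate carbon (future C6) adds in a Michael reaction to the β-carbon of 2 (future C1) and forges the quaternary–tertiary C1–C6 bond to give 1,5-diketone 3; the enol of the remaining methyl ketone (C3=O, nucleophilic carbon C4) then attacks the chelation-activated acetoacetate ketone (C5) and closes the six-membered ring at C4–C5 to aldol 4, whose dehydration (E1cB through the C3 enol, water removed azeotropically) turns this bond into the C4=C5 double bond of enone 5. The closest known reaction type is the Robinson-type (Michael/aldol-condensation) annulation of β-keto esters with enones. The ring is closed in the 6-(enolendo)-exo-trig mode. The only new stereocentre, C6 (ester C1), is not controlled: as the γ-carbon of the enone and the α-carbon of the ester it is a vinylogous β-keto ester position that should racemise readily, so 5 is taken on as the racemate and C6 is fixed in step 2. The step needs chemoselectivity between this aldol mode, the alternative aldol (acetyl CH3 onto C3=O) and Claisen-type acylation of C4 by the ester; it is secured by the alkoxide-free Lewis-acidic conditions (no Claisen), by the higher electrophilicity of the zinc-chelated acetoacetate ketone, by the gem-dimethyl (Thorpe–Ingold) effect at C1, and because only this mode ends in the conjugated, thermodynamically favoured enone under reversible, water-removing conditions.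

Step 2
Reactants: 5 (±)-ethyl 2,6,6-trimethyl-4-oxocyclohex-2-ene-1-carboxylate
Product: 6 ethyl (1R,4R)-4-hydroxy-2,6,6-trimethylcyclohex-2-ene-1-carboxylate
Conditions: (S)-2-methyl-CBS-oxazaborolidine [(3aS)-1-methyl-3,3-diphenyltetrahydro-1H,3H-pyrrolo[1,2-c][1,3,2]oxazaborole, C18H20BNO] (0.2 equiv), catecholborane (1.5 equiv), toluene, −78 °C; aq. NaOH; chromatographic separation of the C1 epimers
Reagents that add atoms: none
Why: Corey–Bakshi–Shibata reduction, in which the oxazaborolidine–borane complex binds the enone carbonyl with the alkenyl flank as the large and the CH2 flank as the small group and should deliver hydride to give the 4R carbinol (carotenoid C3) from both enantiomers of 5, so that the labile C1 (carotenoid C6) is fixed as two separable diastereomers of which trans-6 is collected, while the cis-isomer can be re-oxidised with MnO2 to 5, which racemises, and recycled.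

Step 3
Reactants: 6 ethyl (1R,4R)-4-hydroxy-2,6,6-trimethylcyclohex-2-ene-1-carboxylate
Product: 7 ethyl (1R,4R)-4-[(tert-butyldimethylsilyl)oxy]-2,6,6-trimethylcyclohex-2-ene-1-carboxylate
Conditions: TBSCl, imidazole, DMF, 23 °C
Reagents that add atoms: tert-butyldimethylsilyl chloride, CC(C)(C)[Si](C)(C)Cl
Why: Imidazole-mediated O-silylation protects the allylic ring hydroxyl, so that only the side-chain hydroxyl is activated in step 8, and touches no stereocentre.

Step 4
Reactants: 7 ethyl (1R,4R)-4-[(tert-butyldimethylsilyl)oxy]-2,6,6-trimethylcyclohex-2-ene-1-carboxylate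
Product: 8 [(1R,4R)-4-[(tert-butyldimethylsilyl)oxy]-2,6,6-trimethylcyclohex-2-en-1-yl]methanol
Conditions: LiAlH4, Et2O, 0 °C
Reagents that add atoms: none
Why: Hydride reduction of the ester with LiAlH4 brings C7 to the alcohol level under conditions that are not basic enough to epimerise the ester α-carbon and that leave the silyl ether and the trisubstituted olefin untouched.

Step 5
Reactants: 8 [(1R,4R)-4-[(tert-butyldimethylsilyl)oxy]-2,6,6-trimethylcyclohex-2-en-1-yl]methanol
Product: 9 (1R,4R)-4-[(tert-butyldimethylsilyl)oxy]-2,6,6-trimethylcyclohex-2-ene-1-carbaldehyde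
Conditions: Dess–Martin periodinane (1,1,1-triacetoxy-1,1-dihydro-1,2-benziodoxol-3(1H)-one), NaHCO3, CH2Cl2, 0 °C
Reagents that add atoms: none
Why: Dess–Martin oxidation under buffered, non-basic conditions should give the β,γ-unsaturated aldehyde without epimerisation at C6 or migration of the ring double bond into conjugation.

Step 6
Reactants: 9 (1R,4R)-4-[(tert-butyldimethylsilyl)oxy]-2,6,6-trimethylcyclohex-2-ene-1-carbaldehyde; 10 triethyl 3-methyl-4-phosphonocrotonate [ethyl (2E)-4-(diethoxyphosphoryl)-3-methylbut-2-enoate]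
Product: 11 ethyl (2E,4E)-5-[(1R,4R)-4-[(tert-butyldimethylsilyl)oxy]-2,6,6-trimethylcyclohex-2-en-1-yl]-3-methylpenta-2,4-dienoate
Conditions: 10 (1.3 equiv), LiN(SiMe3)2 (1.2 equiv), THF, −78 °C; then 9, −78 → 0 °C
Reagents that add atoms: none
Why: Horner–Wadsworth–Emmons olefination, in which the delocalised, weakly basic phosphonate anion (pre-formed, no free amide base) adds to the hindered aldehyde and collapses through the favoured anti-oxaphosphetane to the (E)-C7=C8 bond, while the 9E geometry is carried by the reagent.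

Step 7
Reactants: 11 ethyl (2E,4E)-5-[(1R,4R)-4-[(tert-butyldimethylsilyl)oxy]-2,6,6-trimethylcyclohex-2-en-1-yl]-3-methylpenta-2,4-dienoate
Product: 12 (2E,4E)-5-[(1R,4R)-4-[(tert-butyldimethylsilyl)oxy]-2,6,6-trimethylcyclohex-2-en-1-yl]-3-methylpenta-2,4-dien-1-ol
Conditions: i-Bu2AlH (2.5 equiv), CH2Cl2, −78 °C; Rochelle salt work-up
Reagents that add atoms: none
Why: 1,2-Reduction of the dienoate with i-Bu2AlH gives the dienylic alcohol without touching the diene, the silyl ether or the stereocentres.

Step 8
Reactants: 12 (2E,4E)-5-[(1R,4R)-4-[(tert-butyldimethylsilyl)oxy]-2,6,6-trimethylcyclohex-2-en-1-yl]-3-methylpenta-2,4-dien-1-ol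
Product: 14 [(2E,4E)-5-[(1R,4R)-4-[(tert-butyldimethylsilyl)oxy]-2,6,6-trimethylcyclohex-2-en-1-yl]-3-methylpenta-2,4-dien-1-yl]triphenylphosphonium bromide, via allylic bromide 13 (not isolated)
Conditions: CBr4, PPh3, 2,6-dimethylpyridine, CH2Cl2, −20 °C; then PPh3, EtOAc, 23 °C, dark
Reagents that add atoms: triphenylphosphine, c1ccc(cc1)P(c1ccccc1)c1ccccc1; carbon tetrabromide, BrC(Br)(Br)Br
Why: The Appel reaction converts only the free primary dienylic alcohol under neutral conditions (the ring allylic oxygen is silylated and no acid is present), and the labile bromide is quaternised in the same flask by displacement with PPh3 to the primary phosphonium salt.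

Step 9
Reactants: 14 the C15 phosphonium bromide (2.2 equiv); 15 (2E,4E,6E)-2,7-dimethylocta-2,4,6-trienedial (1 equiv)
Product: 17 (3R,3'R,6R,6'R)-3,3'-bis[(tert-butyldimethylsilyl)oxy]-ε,ε-carotene, via apo-aldehyde 16 (not isolated)
Conditions: NaOMe, MeOH/CH2Cl2, 0 → 23 °C, argon, dark; then heptane, reflux (Z → E)
Reagents that add atoms: none
Why: Two-fold Wittig olefination of the dialdehyde with the semi-stabilised C15 ylide builds C11=C12 and C11'=C12', the Z isomers at the new disubstituted double bonds should isomerise thermally to the all-E polyene, and any minor enantiomer of the end group ends up mainly in the separable meso-type (3R,6R,3'S,6'S) diastereomer (Horeau amplification).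

Step 10
Reactants: 17 (3R,3'R,6R,6'R)-3,3'-bis[(tert-butyldimethylsilyl)oxy]-ε,ε-carotene
Product: 18 (3R,3'R,6R,6'R)-ε,ε-carotene-3,3'-diol (the target)
Conditions: Bu4NF, THF, 0 → 23 °C, argon, dark
Reagents that add atoms: none
Why: Fluoride-mediated desilylation cleaves the two Si–O bonds without acid, so the acid-labile allylic carbinols and the polyene should survive with retention at C3 and C3'.

**Compound list**

1 | ethyl acetoacetate | CCOC(=O)CC(C)=O | starting material
2 | mesityl oxide (4-methylpent-3-en-2-one) | CC(=O)C=C(C)C | starting material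
3 | ethyl 2-acetyl-3,3-dimethyl-5-oxohexanoate (racemic Michael adduct) | CCOC(=O)C(C(C)=O)C(C)(C)CC(C)=O | intermediate
4 | ethyl 2-hydroxy-2,6,6-trimethyl-4-oxocyclohexane-1-carboxylate (aldol, stereoisomer mixture) | CCOC(=O)C1C(C)(O)CC(=O)CC1(C)C | intermediate
5 | (±)-ethyl 2,6,6-trimethyl-4-oxocyclohex-2-ene-1-carboxylate | CCOC(=O)C1C(C)=CC(=O)CC1(C)C | intermediate
6 | ethyl (1R,4R)-4-hydroxy-2,6,6-trimethylcyclohex-2-ene-1-carboxylate | CC1=C[C@H](O)CC(C)(C)[C@H]1C(=O)OCC | intermediate
7 | ethyl (1R,4R)-4-[(tert-butyldimethylsilyl)oxy]-2,6,6-trimethylcyclohex-2-ene-1-carboxylate | CC1=C[C@H](O[Si](C)(C)C(C)(C)C)CC(C)(C)[C@H]1C(=O)OCC | intermediate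
8 | [(1R,4R)-4-[(tert-butyldimethylsilyl)oxy]-2,6,6-trimethylcyclohex-2-en-1-yl]methanol | CC1=C[C@H](O[Si](C)(C)C(C)(C)C)CC(C)(C)[C@H]1CO | intermediate
9 | (1R,4R)-4-[(tert-butyldimethylsilyl)oxy]-2,6,6-trimethylcyclohex-2-ene-1-carbaldehyde | CC1=C[C@H](O[Si](C)(C)C(C)(C)C)CC(C)(C)[C@H]1C=O | intermediate
10 | triethyl 3-methyl-4-phosphonocrotonate [ethyl (2E)-4-(diethoxyphosphoryl)-3-methylbut-2-enoate] | CCOC(=O)/C=C(C)/CP(=O)(OCC)OCC | starting material
11 | ethyl (2E,4E)-5-[(1R,4R)-4-[(tert-butyldimethylsilyl)oxy]-2,6,6-trimethylcyclohex-2-en-1-yl]-3-methylpenta-2,4-dienoate | CC1=C[C@H](O[Si](C)(C)C(C)(C)C)CC(C)(C)[C@H]1/C=C/C(C)=C/C(=O)OCC | intermediate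
12 | (2E,4E)-5-[(1R,4R)-4-[(tert-butyldimethylsilyl)oxy]-2,6,6-trimethylcyclohex-2-en-1-yl]-3-methylpenta-2,4-dien-1-ol | CC1=C[C@H](O[Si](C)(C)C(C)(C)C)CC(C)(C)[C@H]1/C=C/C(C)=C/CO | intermediate
13 | (2E,4E)-5-[(1R,4R)-4-[(tert-butyldimethylsilyl)oxy]-2,6,6-trimethylcyclohex-2-en-1-yl]-3-methylpenta-2,4-dien-1-yl bromide | CC1=C[C@H](O[Si](C)(C)C(C)(C)C)CC(C)(C)[C@H]1/C=C/C(C)=C/CBr | intermediate
14 | [(2E,4E)-5-[(1R,4R)-4-[(tert-butyldimethylsilyl)oxy]-2,6,6-trimethylcyclohex-2-en-1-yl]-3-methylpenta-2,4-dien-1-yl]triphenylphosphonium bromide | CC1=C[C@H](O[Si](C)(C)C(C)(C)C)CC(C)(C)[C@H]1/C=C/C(C)=C/C[P+](c1ccccc1)(c1ccccc1)c1ccccc1.[Br-] | intermediate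
15 | (2E,4E,6E)-2,7-dimethylocta-2,4,6-trienedial | O=C/C(C)=C/C=C/C=C(C)/C=O | starting material
16 | (2E,4E,6E,8E,10E,12E)-13-[(1R,4R)-4-[(tert-butyldimethylsilyl)oxy]-2,6,6-trimethylcyclohex-2-en-1-yl]-2,7,11-trimethyltrideca-2,4,6,8,10,12-hexaenal | CC1=C[C@H](O[Si](C)(C)C(C)(C)C)CC(C)(C)[C@H]1/C=C/C(C)=C/C=C/C(C)=C/C=C/C=C(C)/C=O | intermediate
17 | (3R,3'R,6R,6'R)-3,3'-bis[(tert-butyldimethylsilyl)oxy]-ε,ε-carotene | CC1=C[C@H](O[Si](C)(C)C(C)(C)C)CC(C)(C)[C@H]1/C=C/C(C)=C/C=C/C(C)=C/C=C/C=C(C)/C=C/C=C(C)/C=C/[C@H]1C(C)=C[C@H](O[Si](C)(C)C(C)(C)C)CC1(C)C | intermediate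
18 | (3R,3'R,6R,6'R)-ε,ε-carotene-3,3'-diol | CC1=C[C@H](O)CC(C)(C)[C@H]1/C=C/C(C)=C/C=C/C(C)=C/C=C/C=C(C)/C=C/C=C(C)/C=C/[C@H]1C(C)=C[C@H](O)CC1(C)C | target

**Step count**

Total step count: 10. Longest linear sequence: 10 steps (1 and 2 to 18); 14 is used twice in step 9.

**Steps most likely to fail**

Step 2. Reagent control may be incomplete: in the (1S)-series of 5 the ring's own facial bias can compete with the catalyst and leak the enantiomer of 6 into the trans fraction, and the two C1 epimers may be hard to separate. Fallback, setting out from 5 and returning at 6: 5 is reduced without a chiral reagent under Luche conditions (NaBH4, CeCl3·7H2O, MeOH, −20 °C). The racemic trans-alcohol, (±)-ethyl (1R*,4R*)-4-hydroxy-2,6,6-trimethylcyclohex-2-ene-1-carboxylate F1, is separated from the cis-racemate and esterified with (S)-2-methoxy-2-phenylacetic acid (N,N'-dicyclohexylcarbodiimide, 4-(dimethylamino)pyridine, CH2Cl2). The two diastereomeric esters are separated by chromatography or crystallisation, and the configuration is assigned from the shielding pattern of the O-methylmandelate. The (1R,4R)-diastereomer, ethyl (1R,4R)-4-{[(2S)-2-methoxy-2-phenylacetyl]oxy}-2,6,6-trimethylcyclohex-2-ene-1-carboxylate F2, is cleaved with K2CO3 in EtOH to give 6.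

Step 6. The phosphonate anion may deprotonate the α-carbon of the hindered aldehyde faster than it adds, which would epimerise C6 or move the ring double bond into conjugation; part of the product may also form as the 9Z isomer. Fallback, setting out from 9 and returning at 11: 9 is heated with the salt-free, non-basic stabilised ylide 1-(triphenylphosphoranylidene)propan-2-one (toluene, 90 °C) to give the enone (3E)-4-[(1R,4R)-4-[(tert-butyldimethylsilyl)oxy]-2,6,6-trimethylcyclohex-2-en-1-yl]but-3-en-2-one F3. F3 is extended by a Horner–Wadsworth–Emmons reaction with triethyl phosphonoacetate (NaH, THF, 0 → 23 °C) to 11, and the 9Z isomer is removed by chromatography.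

Step 9. The second olefination may stay incomplete and the two new double bonds may form as Z/E mixtures that isomerise only partly, with losses by oxidation of the long polyene. Fallback, setting out from 12 (and 15) and returning at 17, with reversed polarity and E-selective phosphonate chemistry: 12 is oxidised with MnO2 (CH2Cl2, 23 °C) to (2E,4E)-5-[(1R,4R)-4-[(tert-butyldimethylsilyl)oxy]-2,6,6-trimethylcyclohex-2-en-1-yl]-3-methylpenta-2,4-dienal F4. Separately, 15 is reduced (NaBH4, MeOH, 0 °C) to (2E,4E,6E)-2,7-dimethylocta-2,4,6-triene-1,8-diol F5, brominated (PBr3, Et2O, −10 °C) to (2E,4E,6E)-1,8-dibromo-2,7-dimethylocta-2,4,6-triene F6, and heated with P(OEt)3 (Michaelis–Arbuzov reaction) to tetraethyl [(2E,4E,6E)-2,7-dimethylocta-2,4,6-triene-1,8-diyl]bis(phosphonate) F7. Double Horner–Wadsworth–Emmons reaction of F7 with two equivalents of F4 (KOt-Bu, THF, −30 → 0 °C) gives 17.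

**Further compounds**

F1 | step 2 | (±)-ethyl (1R*,4R*)-4-hydroxy-2,6,6-trimethylcyclohex-2-ene-1-carboxylate (racemate, both enantiomers written) | CC1=C[C@H](O)CC(C)(C)[C@H]1C(=O)OCC.CC1=C[C@@H](O)CC(C)(C)[C@@H]1C(=O)OCC
F2 | step 2 | ethyl (1R,4R)-4-{[(2S)-2-methoxy-2-phenylacetyl]oxy}-2,6,6-trimethylcyclohex-2-ene-1-carboxylate | CC1=C[C@H](OC(=O)[C@@H](OC)c2ccccc2)CC(C)(C)[C@H]1C(=O)OCC
F3 | step 6 | (3E)-4-[(1R,4R)-4-[(tert-butyldimethylsilyl)oxy]-2,6,6-trimethylcyclohex-2-en-1-yl]but-3-en-2-one | CC1=C[C@H](O[Si](C)(C)C(C)(C)C)CC(C)(C)[C@H]1/C=C/C(C)=O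
F4 | step 9 | (2E,4E)-5-[(1R,4R)-4-[(tert-butyldimethylsilyl)oxy]-2,6,6-trimethylcyclohex-2-en-1-yl]-3-methylpenta-2,4-dienal | CC1=C[C@H](O[Si](C)(C)C(C)(C)C)CC(C)(C)[C@H]1/C=C/C(C)=C/C=O
F5 | step 9 | (2E,4E,6E)-2,7-dimethylocta-2,4,6-triene-1,8-diol | OC/C(C)=C/C=C/C=C(C)/CO
F6 | step 9 | (2E,4E,6E)-1,8-dibromo-2,7-dimethylocta-2,4,6-triene | BrC/C(C)=C/C=C/C=C(C)/CBr
F7 | step 9 | tetraethyl [(2E,4E,6E)-2,7-dimethylocta-2,4,6-triene-1,8-diyl]bis(phosphonate) | CCOP(=O)(OCC)C/C(C)=C/C=C/C=C(C)/CP(=O)(OCC)OCC
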